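**Plan**

1. Retrosynthesis: cut the two gallate C–O bonds, then the lower pyran at C4–C4a (arene–epoxide) and O1–C2 (Mitsunobu). This separates an aryl oxiranyl carbinol from an upper flavan that carries one free phenol para to the interflavan bond.
2. Cut the upper pyran at O1–C2 and C2–aryl (aryl ketone from a Weinreb amide), then C3–O (enolate hydroxylation), to reach a 4-aryl-3,4-dihydrocoumarin. Remove its ring oxygen (O1–C8a) to reach a 3-arylindan-1-one, which is cut at C3–C3a (Nazarov) and at the alkene (Knoevenagel).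
3. Enabling feature: the upper C-ring is a benzo-fused six-membered ring whose only heteroatom, O1, lies between aryl carbon C8a and C2. Deleting O1 leaves a five-membered aryl ketone ring (C8a–C(=O)–C3–C4–C4a) that already holds the C4 stereocentre and the phloroglucinol ring of the lower unit.
4. Forward: indanone ring (Nazarov), then the six-membered lactone by oxygen insertion, then the lactone is opened at its acyl C–O bond (O1–C8a kept) and re-closed as the upper pyran. The lower pyran follows by O-alkylation and arene–epoxide closure, then two gallates and hydrogenolysis.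
5. Stereochemistry: upper C4 from a Cu(II)–bis(oxazoline) Nazarov cyclisation; C3 trans to it by enolate hydroxylation; C2 by chelation-controlled reduction followed by Mitsunobu inversion. Lower C2/C3 come from a Sharpless kinetic-resolution epoxy alcohol (C2 inverted on etherification, C3 retained).

Key step: step 7

Abbreviations: BnO = benzyloxy, TIPSO = (triisopropylsilyl)oxy.
Assumption: one enantiomer of the Cu(II)–Ph-box catalyst of step 5 is taken to give the (3R) series; a calibration run settles which is used.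

**Route**

Step 1
Reactants: 1 3,5-bis(BnO)phenol
Product: 3 2,6-bis(BnO)-4-hydroxybenzaldehyde, via iminium salt 2 (not isolated)
Conditions: POCl3, DMF, 0 °C → rt; then aq. NaOAc
Reagents that add atoms: N,N-dimethylformamide CN(C)C=O; water O
Why: Vilsmeier–Haack formylation, in which the position para to the free hydroxyl (between the two benzyloxy groups) is the most activated and least hindered site, so the 4-hydroxy aldehyde should be the main product and the hydrogen-bonded ortho isomer is removed by chromatography.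

Step 2
Reactants: 3 2,6-bis(BnO)-4-hydroxybenzaldehyde
Product: 4 2,6-bis(BnO)-4-(TIPSO)benzaldehyde
Conditions: TIPSCl, imidazole, DMF, rt
Reagents that add atoms: chlorotriisopropylsilane CC(C)[Si](Cl)(C(C)C)C(C)C
Why: Silyl ether formation at the only free phenol marks the oxygen that later becomes O1 of the lower unit with a group that tolerates the Lewis acid, peracid, enolate and organolithium steps ahead.

Step 3
Reactants: 5 3′,5′-bis(BnO)acetophenone
Product: 6 allyl 3-[3,5-bis(BnO)phenyl]-3-oxopropanoate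
Conditions: NaH, diallyl carbonate, THF, reflux
Reagents that add atoms: diallyl carbonate C=CCOC(=O)OCC=C
Why: Crossed Claisen condensation (C-acylation of the ketone enolate by a carbonate), driven by deprotonation of the β-keto ester, installs the ester that activates the Nazarov substrate and is later removed under neutral Pd(0) conditions.

Step 4
Reactants: 4 2,6-bis(BnO)-4-(TIPSO)benzaldehyde; 6 allyl 3-[3,5-bis(BnO)phenyl]-3-oxopropanoate
Product: 7 allyl 2-[3,5-bis(BnO)benzoyl]-3-[2,6-bis(BnO)-4-(TIPSO)phenyl]prop-2-enoate (E/Z mixture)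
Conditions: piperidine (cat.), AcOH (cat.), toluene, reflux, Dean–Stark
Reagents that add atoms: none
Why: Knoevenagel condensation with azeotropic removal of water joins the two aromatic halves without hydroxide (which would attack the aryl silyl ether), and the E/Z isomers interconvert under the Lewis acid of the next step.

Step 5
Reactants: 7 allyl 2-[3,5-bis(BnO)benzoyl]-3-[2,6-bis(BnO)-4-(TIPSO)phenyl]prop-2-enoate
Product: 8 allyl (2R,3R)-4,6-bis(BnO)-3-[2,6-bis(BnO)-4-(TIPSO)phenyl]-1-oxoindane-2-carboxylate (trans, in equilibrium with its enol)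
Conditions: Cu(OTf)2 (10 mol %), Ph-box (11 mol %, the enantiomer that gives the (2R,3R)-keto ester), 4 Å MS, ClCH2CH2Cl, 40 °C
Reagents that add atoms: none
Why: Chiral Lewis acid-catalysed Nazarov cyclisation of an aryl vinyl β-keto ester, in which two-point binding to Cu(II)–bis(oxazoline) polarises the dienone, the conrotatory 4π closure onto the ring carbon lying between the acyl group and a benzyloxy group (ortho/para-activated) is torquoselective under ligand control and sets C3, and reprotonation gives the trans ester.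

Step 6
Reactants: 8 allyl (2R,3R)-4,6-bis(BnO)-3-[2,6-bis(BnO)-4-(TIPSO)phenyl]-1-oxoindane-2-carboxylate
Product: 10 (3R)-4,6-bis(BnO)-3-[2,6-bis(BnO)-4-(TIPSO)phenyl]indan-1-one, via β-keto acid 9 (not isolated)
Conditions: Pd(PPh3)4 (5 mol %), morpholine, THF, rt
Reagents that add atoms: none
Why: Tsuji-type Pd(0) deallylation with morpholine as allyl acceptor frees the β-keto acid, which decarboxylates at room temperature without touching the C3 stereocentre or the benzyl and silyl ethers.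

Step 7
Reactants: 10 (3R)-4,6-bis(BnO)-3-[2,6-bis(BnO)-4-(TIPSO)phenyl]indan-1-one
Product: 11 (4S)-5,7-bis(BnO)-4-[2,6-bis(BnO)-4-(TIPSO)phenyl]chroman-2-one
Conditions: m-CPBA (1.5 equiv), Sc(OTf)3 (5 mol %), CH2Cl2, 0 °C → rt
Reagents that add atoms: 3-chloroperoxybenzoic acid OOC(=O)c1cccc(Cl)c1
Why: The peracid adds to the Lewis acid-activated ketone to give the Criegee adduct, which collapses by 1,2-shift of ring aryl carbon C7a from carbon to oxygen with loss of 3-chlorobenzoate (Baeyer–Villiger oxidation; closest precedent is the conversion of 1-indanones into 3,4-dihydrocoumarins). No ring is closed by cyclisation: the five-membered carbocycle is expanded by one oxygen atom to the six-membered lactone, whose ring oxygen is the future O1 and whose new bond is O1–C8a. No stereocentre is formed; the benzylic centre (indanone C3, chroman C4) lies outside the migrating framework and is carried over unchanged, R becoming S only through CIP priorities. The step needs migration of the aryl carbon rather than the C2 methylene, which is secured by the higher migratory aptitude of aryl over primary alkyl and by keeping C2 unoxygenated until after this step. It also needs attack at the ketone rather than oxidation of the electron-rich arenes: both benzyloxy groups are meta to the carbonyl and leave it electrophilic, the carbonyl-bearing ring is deactivated, and the free positions of the pendant ring are flanked by the bulky silyloxy group.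

Step 8
Reactants: 11 (4S)-5,7-bis(BnO)-4-[2,6-bis(BnO)-4-(TIPSO)phenyl]chroman-2-one
Product: 13 (3R,4S)-5,7-bis(BnO)-4-[2,6-bis(BnO)-4-(TIPSO)phenyl]-3-hydroxychroman-2-one, via potassium enolate 12 (not isolated)
Conditions: KHMDS, THF, −78 °C; then 3-phenyl-2-(phenylsulfonyl)oxaziridine, −78 °C; AcOH quench
Reagents that add atoms: 3-phenyl-2-(phenylsulfonyl)oxaziridine O=S(=O)(c1ccccc1)N1OC1c1ccccc1
Why: Davis oxaziridine hydroxylation of the lactone enolate at low temperature (which suppresses ketene formation), with the pseudo-axial C4 aryl group blocking one enolate face so that oxygen enters anti to it and the 3,4-trans (3R) alcohol results.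

Step 9
Reactants: 13 (3R,4S)-5,7-bis(BnO)-4-[2,6-bis(BnO)-4-(TIPSO)phenyl]-3-hydroxychroman-2-one
Product: 14 (3R,4S)-3,5,7-tris(BnO)-4-[2,6-bis(BnO)-4-(TIPSO)phenyl]chroman-2-one
Conditions: BnBr, Ag2O, CH2Cl2, rt, dark
Reagents that add atoms: benzyl bromide BrCc1ccccc1
Why: Silver(I) oxide-mediated Williamson benzylation is mild enough to etherify an α-hydroxy aryl ester without epimerisation at C3 or opening of the lactone.

Step 10
Reactants: 14 (3R,4S)-3,5,7-tris(BnO)-4-[2,6-bis(BnO)-4-(TIPSO)phenyl]chroman-2-one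
Product: 15 (2R,3R)-2-(BnO)-3-[2,4-bis(BnO)-6-hydroxyphenyl]-3-[2,6-bis(BnO)-4-(TIPSO)phenyl]-N-methoxy-N-methylpropanamide
Conditions: MeNH(OMe)·HCl, AlMe3, CH2Cl2, 0 °C → rt
Reagents that add atoms: N,O-dimethylhydroxylamine hydrochloride CNOC.Cl
Why: Weinreb aminolysis of the aryl ester by the aluminium amide opens the lactone at its acyl C–O bond under non-epimerising conditions, keeps the O1–C8a bond as a free phenol and fixes the carbonyl at a level that accepts exactly one aryl nucleophile.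

Step 11
Reactants: 15 (2R,3R)-2-(BnO)-3-[2,4-bis(BnO)-6-hydroxyphenyl]-3-[2,6-bis(BnO)-4-(TIPSO)phenyl]-N-methoxy-N-methylpropanamide; 16 4-bromo-1,2-bis(BnO)benzene
Product: 18 (2R,3R)-2-(BnO)-1-[3,4-bis(BnO)phenyl]-3-[2,4-bis(BnO)-6-hydroxyphenyl]-3-[2,6-bis(BnO)-4-(TIPSO)phenyl]propan-1-one, via aryllithium 17 (not isolated)
Conditions: 16 (2.5 equiv), n-BuLi, THF, −78 °C; then 15, −78 → −40 °C; aq. NH4Cl
Reagents that add atoms: none
Why: Bromine–lithium exchange gives the aryllithium, one equivalent of which deprotonates the phenol while a second adds to the Weinreb amide and stops at the chelated tetrahedral intermediate, so the aryl ketone forms without over-addition.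

Step 12
Reactants: 18 (2R,3R)-2-(BnO)-1-[3,4-bis(BnO)phenyl]-3-[2,4-bis(BnO)-6-hydroxyphenyl]-3-[2,6-bis(BnO)-4-(TIPSO)phenyl]propan-1-one
Product: 19 (1S,2R,3R)-2-(BnO)-1-[3,4-bis(BnO)phenyl]-3-[2,4-bis(BnO)-6-hydroxyphenyl]-3-[2,6-bis(BnO)-4-(TIPSO)phenyl]propan-1-ol
Conditions: Zn(BH4)2, Et2O, −30 → 0 °C
Reagents that add atoms: none
Why: Chelation-controlled (Cram-chelate) hydride reduction, in which zinc bridges the ketone and the α-benzyloxy oxygen and hydride attacks the face opposite the bulky diarylmethyl group, giving the anti (1S) benzylic alcohol.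

Step 13
Reactants: 19 (1S,2R,3R)-2-(BnO)-1-[3,4-bis(BnO)phenyl]-3-[2,4-bis(BnO)-6-hydroxyphenyl]-3-[2,6-bis(BnO)-4-(TIPSO)phenyl]propan-1-ol
Product: 20 (2R,3R,4S)-3,5,7-tris(BnO)-2-[3,4-bis(BnO)phenyl]-4-[2,6-bis(BnO)-4-(TIPSO)phenyl]chromane
Conditions: PPh3, DIAD, THF, 0 °C → rt
Reagents that add atoms: none
Why: Intramolecular Mitsunobu etherification, a 6-exo-tet SN2 closure by the phenol with inversion at the benzylic carbon (ionisation being disfavoured by the adjacent benzyloxy group), turns the (1S) carbinol into the (2R) centre and so gives the 2,3-cis-3,4-trans upper unit.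

Step 14
Reactants: 20 (2R,3R,4S)-3,5,7-tris(BnO)-2-[3,4-bis(BnO)phenyl]-4-[2,6-bis(BnO)-4-(TIPSO)phenyl]chromane
Product: 21 3,5-bis(BnO)-4-{(2R,3R,4S)-3,5,7-tris(BnO)-2-[3,4-bis(BnO)phenyl]chroman-4-yl}phenol
Conditions: TBAF, AcOH, THF, 0 °C
Reagents that add atoms: none
Why: Fluoride-mediated desilylation, buffered with acetic acid, frees only the phenol para to the interflavan bond because every other oxygen is a benzyl ether.

Step 15
Reactants: 22 3,4,5-trihydroxybenzaldehyde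
Product: 23 7-hydroxy-2,2-diphenyl-1,3-benzodioxole-5-carbaldehyde
Conditions: Ph2CCl2, K2CO3, MeCN, rt, under Ar
Reagents that add atoms: dichlorodiphenylmethane ClC(Cl)(c1ccccc1)c1ccccc1
Why: Diphenylmethylene ketal formation can only bridge two adjacent oxygens, so the symmetric pyrogallol is desymmetrised with one meta hydroxyl left free, and the ketal is removable by hydrogenolysis at the end.

Step 16
Reactants: 23 7-hydroxy-2,2-diphenyl-1,3-benzodioxole-5-carbaldehyde
Product: 24 2,2-diphenyl-7-(TIPSO)-1,3-benzodioxole-5-carbaldehyde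
Conditions: TIPSCl, imidazole, DMF, rt
Reagents that add atoms: chlorotriisopropylsilane CC(C)[Si](Cl)(C(C)C)C(C)C
Why: Silylation of the remaining phenol gives a group orthogonal to benzyl ethers and the ketal, so the future 3′-galloyl position can be unmasked alone.

Step 17
Reactants: 24 2,2-diphenyl-7-(TIPSO)-1,3-benzodioxole-5-carbaldehyde
Product: 25 rac-1-[2,2-diphenyl-7-(TIPSO)-1,3-benzodioxol-5-yl]prop-2-en-1-ol
Conditions: CH2=CHMgBr, THF, −78 → 0 °C; aq. NH4Cl
Reagents that add atoms: vinylmagnesium bromide C=C[Mg]Br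
Why: Grignard 1,2-addition to the aldehyde gives the racemic aryl vinyl carbinol required for kinetic resolution.

Step 18
Reactants: 25 rac-1-[2,2-diphenyl-7-(TIPSO)-1,3-benzodioxol-5-yl]prop-2-en-1-ol
Product: 26 (S)-[2,2-diphenyl-7-(TIPSO)-1,3-benzodioxol-5-yl][(2R)-oxiran-2-yl]methanol
Conditions: Ti(OiPr)4 (10 mol %), L-(+)-DIPT (15 mol %), t-BuOOH (0.45 equiv), 4 Å MS, CH2Cl2, −20 °C
Reagents that add atoms: tert-butyl hydroperoxide CC(C)(C)OO
Why: Sharpless kinetic resolution, in which the L-(+)-tartrate catalyst epoxidises the (R)-carbinol much faster than its enantiomer and with erythro selectivity, so stopping below half conversion should give the (S)-carbinol/(R)-oxirane epoxy alcohol with both centres set by the catalyst.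

Step 19
Reactants: 21 3,5-bis(BnO)-4-{(2R,3R,4S)-3,5,7-tris(BnO)-2-[3,4-bis(BnO)phenyl]chroman-4-yl}phenol; 26 (S)-[2,2-diphenyl-7-(TIPSO)-1,3-benzodioxol-5-yl][(2R)-oxiran-2-yl]methanol
Product: 27 5-{(R)-[(2R)-oxiran-2-yl][3,5-bis(BnO)-4-{(2R,3R,4S)-3,5,7-tris(BnO)-2-[3,4-bis(BnO)phenyl]chroman-4-yl}phenoxy]methyl}-2,2-diphenyl-7-(TIPSO)-1,3-benzodioxole
Conditions: PPh3, DIAD, toluene, 0 °C → rt
Reagents that add atoms: none
Why: Intermolecular Mitsunobu etherification of the unhindered phenol with the secondary benzylic alcohol proceeds with inversion (the adjacent oxirane disfavours ionisation), forming the lower O1–C2 bond with the (R) configuration.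

Step 20
Reactants: 27 the aryl oxiranylmethyl ether from step 19
Product: 28 (2R,3R)-5,7-bis(BnO)-2-[2,2-diphenyl-7-(TIPSO)-1,3-benzodioxol-5-yl]-6-{(2R,3R,4R)-3,5,7-tris(BnO)-2-[3,4-bis(BnO)phenyl]chroman-4-yl}chroman-3-ol
Conditions: AuCl3 (5 mol %), AgOTf (15 mol %), CH2Cl2, 0 °C → rt
Reagents that add atoms: none
Why: Gold(III)-catalysed intramolecular Friedel–Crafts epoxide–arene cyclisation, in which the activated oxirane is opened at its terminal carbon by the ring position ortho to the ether oxygen (6-endo, activated by three oxygens), closes the lower pyran with C2 and C3 untouched and hence 2,3-cis.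

Step 21
Reactants: 28 the silyl-protected lower flavan-3-ol from step 20
Product: 29 (2R,3R)-5,7-bis(BnO)-2-(7-hydroxy-2,2-diphenyl-1,3-benzodioxol-5-yl)-6-{(2R,3R,4R)-3,5,7-tris(BnO)-2-[3,4-bis(BnO)phenyl]chroman-4-yl}chroman-3-ol
Conditions: TBAF, AcOH, THF, 0 °C
Reagents that add atoms: none
Why: Buffered fluoride desilylation reveals the 3′-phenol, so that it and the 3-hydroxyl of the lower unit are the only free hydroxyls.

Step 22
Reactants: 29 the phenol–alcohol from step 21; 30 3,4,5-tris(BnO)benzoic acid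
Product: 31 3-O,3′-O-bis[3,4,5-tris(BnO)benzoyl] derivative of 29
Conditions: 30 (3 equiv), EDC·HCl, DMAP, CH2Cl2, rt
Reagents that add atoms: none
Why: Steglich (carbodiimide/DMAP) esterification acylates both the secondary alcohol and the phenol with the protected gallic acid, the upper 3-oxygen being held as its benzyl ether.

Step 23
Reactants: 31 the fully protected digallate
Product: 32 epicatechin-(4β→6)-epigallocatechin 3,3′-di-O-gallate (CNP0237700.1)
Conditions: H2 (1 atm), Pd(OH)2/C, THF–MeOH, rt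
Reagents that add atoms: none
Why: Global hydrogenolysis over Pearlman's catalyst cleaves the thirteen benzyl ethers and the diphenylmethylene ketal under neutral conditions that should leave the gallate esters and the benzylic ring C–O bonds intact.

**Compound list**

1 | 3,5-bis(benzyloxy)phenol | Oc1cc(OCc2ccccc2)cc(OCc2ccccc2)c1 | starting material
2 | [2,6-bis(benzyloxy)-4-hydroxyphenyl]methylidene(dimethyl)iminium chloride | C[N+](C)=Cc1c(OCc2ccccc2)cc(O)cc1OCc1ccccc1.[Cl-] | intermediate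
3 | 2,6-bis(benzyloxy)-4-hydroxybenzaldehyde | O=Cc1c(OCc2ccccc2)cc(O)cc1OCc1ccccc1 | intermediate
4 | 2,6-bis(benzyloxy)-4-[(triisopropylsilyl)oxy]benzaldehyde | O=Cc1c(OCc2ccccc2)cc(O[Si](C(C)C)(C(C)C)C(C)C)cc1OCc1ccccc1 | intermediate
5 | 1-[3,5-bis(benzyloxy)phenyl]ethan-1-one | CC(=O)c1cc(OCc2ccccc2)cc(OCc2ccccc2)c1 | starting material
6 | allyl 3-[3,5-bis(benzyloxy)phenyl]-3-oxopropanoate | C=CCOC(=O)CC(=O)c1cc(OCc2ccccc2)cc(OCc2ccccc2)c1 | intermediate
7 | allyl 2-[3,5-bis(benzyloxy)benzoyl]-3-{2,6-bis(benzyloxy)-4-[(triisopropylsilyl)oxy]phenyl}prop-2-enoate (E/Z mixture) | C=CCOC(=O)C(=Cc1c(OCc2ccccc2)cc(O[Si](C(C)C)(C(C)C)C(C)C)cc1OCc1ccccc1)C(=O)c1cc(OCc2ccccc2)cc(OCc2ccccc2)c1 | intermediate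
8 | allyl (2R,3R)-4,6-bis(benzyloxy)-3-{2,6-bis(benzyloxy)-4-[(triisopropylsilyl)oxy]phenyl}-1-oxo-2,3-dihydro-1H-indene-2-carboxylate | O=C1[C@H](C(=O)OCC=C)[C@@H](c2c(OCc3ccccc3)cc(O[Si](C(C)C)(C(C)C)C(C)C)cc2OCc2ccccc2)c2c(OCc3ccccc3)cc(OCc3ccccc3)cc21 | intermediate
9 | (2R,3R)-4,6-bis(benzyloxy)-3-{2,6-bis(benzyloxy)-4-[(triisopropylsilyl)oxy]phenyl}-1-oxo-2,3-dihydro-1H-indene-2-carboxylic acid | O=C1[C@H](C(=O)O)[C@@H](c2c(OCc3ccccc3)cc(O[Si](C(C)C)(C(C)C)C(C)C)cc2OCc2ccccc2)c2c(OCc3ccccc3)cc(OCc3ccccc3)cc21 | intermediate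
10 | (3R)-4,6-bis(benzyloxy)-3-{2,6-bis(benzyloxy)-4-[(triisopropylsilyl)oxy]phenyl}-2,3-dihydro-1H-inden-1-one | O=C1C[C@@H](c2c(OCc3ccccc3)cc(O[Si](C(C)C)(C(C)C)C(C)C)cc2OCc2ccccc2)c2c(OCc3ccccc3)cc(OCc3ccccc3)cc21 | intermediate
11 | (4S)-5,7-bis(benzyloxy)-4-{2,6-bis(benzyloxy)-4-[(triisopropylsilyl)oxy]phenyl}-3,4-dihydro-2H-chromen-2-one | O=C1C[C@@H](c2c(OCc3ccccc3)cc(O[Si](C(C)C)(C(C)C)C(C)C)cc2OCc2ccccc2)c2c(OCc3ccccc3)cc(OCc3ccccc3)cc2O1 | intermediate
12 | potassium (4S)-5,7-bis(benzyloxy)-4-{2,6-bis(benzyloxy)-4-[(triisopropylsilyl)oxy]phenyl}-4H-chromen-2-olate | [K+].[O-]C1=C[C@@H](c2c(OCc3ccccc3)cc(O[Si](C(C)C)(C(C)C)C(C)C)cc2OCc2ccccc2)c2c(OCc3ccccc3)cc(OCc3ccccc3)cc2O1 | intermediate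
13 | (3R,4S)-5,7-bis(benzyloxy)-4-{2,6-bis(benzyloxy)-4-[(triisopropylsilyl)oxy]phenyl}-3-hydroxy-3,4-dihydro-2H-chromen-2-one | O=C1[C@H](O)[C@@H](c2c(OCc3ccccc3)cc(O[Si](C(C)C)(C(C)C)C(C)C)cc2OCc2ccccc2)c2c(OCc3ccccc3)cc(OCc3ccccc3)cc2O1 | intermediate
14 | (3R,4S)-3,5,7-tris(benzyloxy)-4-{2,6-bis(benzyloxy)-4-[(triisopropylsilyl)oxy]phenyl}-3,4-dihydro-2H-chromen-2-one | O=C1[C@H](OCc2ccccc2)[C@@H](c2c(OCc3ccccc3)cc(O[Si](C(C)C)(C(C)C)C(C)C)cc2OCc2ccccc2)c2c(OCc3ccccc3)cc(OCc3ccccc3)cc2O1 | intermediate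
15 | (2R,3R)-2-(benzyloxy)-3-[2,4-bis(benzyloxy)-6-hydroxyphenyl]-3-{2,6-bis(benzyloxy)-4-[(triisopropylsilyl)oxy]phenyl}-N-methoxy-N-methylpropanamide | CON(C)C(=O)[C@H](OCc1ccccc1)[C@@H](c1c(OCc2ccccc2)cc(O[Si](C(C)C)(C(C)C)C(C)C)cc1OCc1ccccc1)c1c(O)cc(OCc2ccccc2)cc1OCc1ccccc1 | intermediate
16 | 4-bromo-1,2-bis(benzyloxy)benzene | Brc1ccc(OCc2ccccc2)c(OCc2ccccc2)c1 | starting material
17 | [3,4-bis(benzyloxy)phenyl]lithium | [Li]c1ccc(OCc2ccccc2)c(OCc2ccccc2)c1 | intermediate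
18 | (2R,3R)-2-(benzyloxy)-1-[3,4-bis(benzyloxy)phenyl]-3-[2,4-bis(benzyloxy)-6-hydroxyphenyl]-3-{2,6-bis(benzyloxy)-4-[(triisopropylsilyl)oxy]phenyl}propan-1-one | O=C(c1ccc(OCc2ccccc2)c(OCc2ccccc2)c1)[C@H](OCc1ccccc1)[C@@H](c1c(OCc2ccccc2)cc(O[Si](C(C)C)(C(C)C)C(C)C)cc1OCc1ccccc1)c1c(O)cc(OCc2ccccc2)cc1OCc1ccccc1 | intermediate
19 | (1S,2R,3R)-2-(benzyloxy)-1-[3,4-bis(benzyloxy)phenyl]-3-[2,4-bis(benzyloxy)-6-hydroxyphenyl]-3-{2,6-bis(benzyloxy)-4-[(triisopropylsilyl)oxy]phenyl}propan-1-ol | O[C@@H](c1ccc(OCc2ccccc2)c(OCc2ccccc2)c1)[C@H](OCc1ccccc1)[C@@H](c1c(OCc2ccccc2)cc(O[Si](C(C)C)(C(C)C)C(C)C)cc1OCc1ccccc1)c1c(O)cc(OCc2ccccc2)cc1OCc1ccccc1 | intermediate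
20 | (2R,3R,4S)-3,5,7-tris(benzyloxy)-2-[3,4-bis(benzyloxy)phenyl]-4-{2,6-bis(benzyloxy)-4-[(triisopropylsilyl)oxy]phenyl}-3,4-dihydro-2H-chromene | CC(C)[Si](C(C)C)(C(C)C)Oc1cc(OCc2ccccc2)c([C@H]2c3c(OCc4ccccc4)cc(OCc4ccccc4)cc3O[C@H](c3ccc(OCc4ccccc4)c(OCc4ccccc4)c3)[C@@H]2OCc2ccccc2)c(OCc2ccccc2)c1 | intermediate
21 | 3,5-bis(benzyloxy)-4-{(2R,3R,4S)-3,5,7-tris(benzyloxy)-2-[3,4-bis(benzyloxy)phenyl]-3,4-dihydro-2H-chromen-4-yl}phenol | Oc1cc(OCc2ccccc2)c([C@H]2c3c(OCc4ccccc4)cc(OCc4ccccc4)cc3O[C@H](c3ccc(OCc4ccccc4)c(OCc4ccccc4)c3)[C@@H]2OCc2ccccc2)c(OCc2ccccc2)c1 | intermediate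
22 | 3,4,5-trihydroxybenzaldehyde | O=Cc1cc(O)c(O)c(O)c1 | starting material
23 | 7-hydroxy-2,2-diphenyl-1,3-benzodioxole-5-carbaldehyde | O=Cc1cc(O)c2OC(c3ccccc3)(c3ccccc3)Oc2c1 | intermediate
24 | 2,2-diphenyl-7-[(triisopropylsilyl)oxy]-1,3-benzodioxole-5-carbaldehyde | O=Cc1cc(O[Si](C(C)C)(C(C)C)C(C)C)c2OC(c3ccccc3)(c3ccccc3)Oc2c1 | intermediate
25 | rac-1-{2,2-diphenyl-7-[(triisopropylsilyl)oxy]-1,3-benzodioxol-5-yl}prop-2-en-1-ol | C=CC(O)c1cc(O[Si](C(C)C)(C(C)C)C(C)C)c2OC(c3ccccc3)(c3ccccc3)Oc2c1 | intermediate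
26 | (S)-{2,2-diphenyl-7-[(triisopropylsilyl)oxy]-1,3-benzodioxol-5-yl}[(2R)-oxiran-2-yl]methanol | O[C@H]([C@H]1CO1)c1cc(O[Si](C(C)C)(C(C)C)C(C)C)c2OC(c3ccccc3)(c3ccccc3)Oc2c1 | intermediate
27 | 5-{(R)-[(2R)-oxiran-2-yl][3,5-bis(benzyloxy)-4-{(2R,3R,4S)-3,5,7-tris(benzyloxy)-2-[3,4-bis(benzyloxy)phenyl]chroman-4-yl}phenoxy]methyl}-2,2-diphenyl-7-[(triisopropylsilyl)oxy]-1,3-benzodioxole | CC(C)[Si](C(C)C)(C(C)C)Oc1cc([C@@H](Oc3cc(OCc6ccccc6)c([C@H]4c5c(OCc6ccccc6)cc(OCc6ccccc6)cc5O[C@H](c5ccc(OCc6ccccc6)c(OCc6ccccc6)c5)[C@@H]4OCc4ccccc4)c(OCc4ccccc4)c3)[C@H]2CO2)cc2OC(c3ccccc3)(c3ccccc3)Oc12 | intermediate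
28 | (2R,3R)-5,7-bis(benzyloxy)-2-{2,2-diphenyl-7-[(triisopropylsilyl)oxy]-1,3-benzodioxol-5-yl}-6-{(2R,3R,4R)-3,5,7-tris(benzyloxy)-2-[3,4-bis(benzyloxy)phenyl]chroman-4-yl}chroman-3-ol (C4 of the upper unit has the same spatial arrangement as in 20; the descriptor changes by CIP priority only) | CC(C)[Si](C(C)C)(C(C)C)Oc1cc([C@H]2Oc3cc(OCc6ccccc6)c([C@H]4c5c(OCc6ccccc6)cc(OCc6ccccc6)cc5O[C@H](c5ccc(OCc6ccccc6)c(OCc6ccccc6)c5)[C@@H]4OCc4ccccc4)c(OCc4ccccc4)c3C[C@H]2O)cc2OC(c3ccccc3)(c3ccccc3)Oc12 | intermediate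
29 | (2R,3R)-5,7-bis(benzyloxy)-2-(7-hydroxy-2,2-diphenyl-1,3-benzodioxol-5-yl)-6-{(2R,3R,4R)-3,5,7-tris(benzyloxy)-2-[3,4-bis(benzyloxy)phenyl]chroman-4-yl}chroman-3-ol | Oc1cc([C@H]2Oc3cc(OCc6ccccc6)c([C@H]4c5c(OCc6ccccc6)cc(OCc6ccccc6)cc5O[C@H](c5ccc(OCc6ccccc6)c(OCc6ccccc6)c5)[C@@H]4OCc4ccccc4)c(OCc4ccccc4)c3C[C@H]2O)cc2OC(c3ccccc3)(c3ccccc3)Oc12 | intermediate
30 | 3,4,5-tris(benzyloxy)benzoic acid | OC(=O)c1cc(OCc2ccccc2)c(OCc2ccccc2)c(OCc2ccccc2)c1 | starting material
31 | (2R,3R)-5,7-bis(benzyloxy)-2-{2,2-diphenyl-7-[3,4,5-tris(benzyloxy)benzoyloxy]-1,3-benzodioxol-5-yl}-6-{(2R,3R,4R)-3,5,7-tris(benzyloxy)-2-[3,4-bis(benzyloxy)phenyl]chroman-4-yl}chroman-3-yl 3,4,5-tris(benzyloxy)benzoate | O=C(Oc1cc([C@H]2Oc3cc(OCc6ccccc6)c([C@H]4c5c(OCc6ccccc6)cc(OCc6ccccc6)cc5O[C@H](c5ccc(OCc6ccccc6)c(OCc6ccccc6)c5)[C@@H]4OCc4ccccc4)c(OCc4ccccc4)c3C[C@H]2OC(=O)c2cc(OCc4ccccc4)c(OCc4ccccc4)c(OCc4ccccc4)c2)cc2OC(c3ccccc3)(c3ccccc3)Oc12)c1cc(OCc2ccccc2)c(OCc2ccccc2)c(OCc2ccccc2)c1 | intermediate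
32 | (2R,3R)-2-[3,4-dihydroxy-5-(3,4,5-trihydroxybenzoyloxy)phenyl]-6-[(2R,3R,4S)-2-(3,4-dihydroxyphenyl)-3,5,7-trihydroxychroman-4-yl]-5,7-dihydroxychroman-3-yl 3,4,5-trihydroxybenzoate (CNP0237700.1) | O=C(Oc1cc([C@H]2Oc3cc(O)c([C@H]4c5c(O)cc(O)cc5O[C@H](c5ccc(O)c(O)c5)[C@@H]4O)c(O)c3C[C@H]2OC(=O)c2cc(O)c(O)c(O)c2)cc(O)c1O)c1cc(O)c(O)c(O)c1 | target

**Step count and risks**

Total steps: 23. Longest linear sequence: 18 steps (1 to 32 through steps 1, 2, 4–14 and 19–23).

Steps most likely to fail: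

Step 5. What may go wrong: weak enantiofacial (torquo) control by the copper complex, or slow ring closure because the trioxygenated β-aryl group over-stabilises the pentadienyl cation, either of which would lower the enantiomeric purity carried through the route. Fallback (resolution in place of asymmetric catalysis): starting from 7, cyclisation with an achiral Lewis acid (Sc(OTf)3, ClCH2CH2Cl, 50 °C) should give the racemic trans keto ester F1. The deallylation–decarboxylation conditions of step 6 then give the racemic indanone F2. Ruthenium-catalysed asymmetric transfer hydrogenation ((R,R)-Ts-DENEB, HCO2H–Et3N, rt), run slightly past half conversion, should reduce the (S)-ketone to its cis-indanol (hydride anti to the C3 aryl group, matched with the catalyst) and leave the (R)-ketone, which is separated and is compound 10.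

Step 20. What may go wrong: ionisation of the benzylic aryl ether, or opening of the oxirane at its internal carbon with aryl shift, in competition with the 6-endo arylation. Fallback (anionic instead of electrophilic ring closure): starting from 21, ortho-bromination of the free phenol (NBS, cat. i-Pr2NH, CH2Cl2, −78 °C; the phenol ring is the most activated arene) would give the bromophenol F3. Mitsunobu coupling with 26 under the conditions of step 19 gives the bromo aryl ether F4. Bromine–lithium exchange (n-BuLi, THF, −78 °C) then generates an aryllithium that opens the oxirane at its terminal carbon and delivers compound 28.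

Step 13. What may go wrong: partial ionisation of the activated, electron-rich benzylic alcohol (SN1 leakage), eroding the inversion at C2. Fallback (C2–aryl bond made on the intact ring instead of the C2–O bond): starting from 14, DIBAL-H (CH2Cl2, −78 °C) gives the lactol F5. Benzenesulfinic acid with CaCl2 converts it into the 2-(phenylsulfonyl)chroman F6. Treatment with the diarylzinc F7 (prepared from 17 and ZnBr2) should ionise the sulfone to the cyclic oxocarbenium ion and deliver the aryl group trans to the pseudo-axial C4 aryl substituent, giving compound 20 directly.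

**Further compounds**

F1 | step 5 | racemic trans allyl 4,6-bis(benzyloxy)-3-{2,6-bis(benzyloxy)-4-[(triisopropylsilyl)oxy]phenyl}-1-oxoindane-2-carboxylate | O=C1C(C(=O)OCC=C)C(c2c(OCc3ccccc3)cc(O[Si](C(C)C)(C(C)C)C(C)C)cc2OCc2ccccc2)c2c(OCc3ccccc3)cc(OCc3ccccc3)cc21
F2 | step 5 | racemic 4,6-bis(benzyloxy)-3-{2,6-bis(benzyloxy)-4-[(triisopropylsilyl)oxy]phenyl}indan-1-one | O=C1CC(c2c(OCc3ccccc3)cc(O[Si](C(C)C)(C(C)C)C(C)C)cc2OCc2ccccc2)c2c(OCc3ccccc3)cc(OCc3ccccc3)cc21
F3 | step 20 | 2-bromo derivative of phenol 21 (bromine ortho to the hydroxyl) | Oc1cc(OCc2ccccc2)c([C@H]2c3c(OCc4ccccc4)cc(OCc4ccccc4)cc3O[C@H](c3ccc(OCc4ccccc4)c(OCc4ccccc4)c3)[C@@H]2OCc2ccccc2)c(OCc2ccccc2)c1Br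
F4 | step 20 | bromo analogue of ether 27 (bromine ortho to the ether oxygen) | CC(C)[Si](C(C)C)(C(C)C)Oc1cc([C@@H](Oc3c(Br)c(OCc6ccccc6)c([C@H]4c5c(OCc6ccccc6)cc(OCc6ccccc6)cc5O[C@H](c5ccc(OCc6ccccc6)c(OCc6ccccc6)c5)[C@@H]4OCc4ccccc4)c(OCc4ccccc4)c3)[C@H]2CO2)cc2OC(c3ccccc3)(c3ccccc3)Oc12
F5 | step 13 | (3R,4S)-3,5,7-tris(benzyloxy)-4-{2,6-bis(benzyloxy)-4-[(triisopropylsilyl)oxy]phenyl}chroman-2-ol (anomeric mixture) | OC1[C@H](OCc2ccccc2)[C@@H](c2c(OCc3ccccc3)cc(O[Si](C(C)C)(C(C)C)C(C)C)cc2OCc2ccccc2)c2c(OCc3ccccc3)cc(OCc3ccccc3)cc2O1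
F6 | step 13 | (3R,4S)-3,5,7-tris(benzyloxy)-4-{2,6-bis(benzyloxy)-4-[(triisopropylsilyl)oxy]phenyl}-2-(phenylsulfonyl)chromane (anomeric mixture) | O=S(=O)(c1ccccc1)C1[C@H](OCc2ccccc2)[C@@H](c2c(OCc3ccccc3)cc(O[Si](C(C)C)(C(C)C)C(C)C)cc2OCc2ccccc2)c2c(OCc3ccccc3)cc(OCc3ccccc3)cc2O1
F7 | step 13 | bis[3,4-bis(benzyloxy)phenyl]zinc | c1ccc(COc2ccc([Zn]c3ccc(OCc4ccccc4)c(OCc4ccccc4)c3)cc2OCc2ccccc2)cc1
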